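The readings are simulated with constants of no real substance; noise was put on by code.

The pitfall is to carry a percentage from flask to flask at the same clock time; carry turnovers instead. For any reading, count the natural logarithm of what has not yet become J or Z, with a minus sign.

| flask | X | L | remark | time |
|---|---|---|---|---|
| ash | 6.7 mM | 2.5 equiv (in portions, 4) | run made earlier; portions every 40 s |  |
| cedar | 20 mM | 2.5 equiv (in portions, 4) | run made earlier; portions every 40 s |  |
| north | 10 mM | 10.0 equiv (in portions, 4) | the portions of L follow each other after 40 s, the first at the start | 2.5 min |
| east | 10 mM | 10.0 equiv (in portions, 4) | the portions of L follow each other after 12 s, the first at the start | 2.5 min |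
| north-east | 10 mM | 2.50 equiv (in portions, 4) | the portions of L follow each other after 40 s, the first at the start | 2.5 min |
| south | 10 mM | 2.50 equiv (in portions, 4) | the portions of L follow each other after 12 s, the first at the start | 2.5 min |

| run | time / s | J / % | Z / % |
|---|---|---|---|
| ash | 10.0 | 6.1 | 0 |
| ash | 12.0 | 6.4 | 0 |
| ash | 25.0 | 11.4 | 0.5 |
| ash | 40.0 | 14.6 | 0.9 |
| ash | 50.0 | 20.2 | 3.9 |
| cedar | 10.0 | 12.7 | 0.5 |
| cedar | 20.0 | 17.5 | 2.7 |
| cedar | 30.0 | 22.8 | 5.1 |
| cedar | 40.0 | 24.2 | 5.2 |
| cedar | 50.0 | 30.1 | 9.9 |

(standard deviation of a reading: 0.5 percentage points)

1. ranking by share of J in all that became J or Z, from high to low, at 2.5 min (north / east / north-east / south)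
2. the share of J in all that became J or Z of the flask you put first, at 2.5 min
3. the share of J in all that became J or Z of the flask you put last, at 2.5 min



Read one row of each run, at 40 s, when the second portion is due. Ash stands at a count of 0.168 and cedar at 0.348. Cedar holds 2.99 times the concentration of ash, but reaches 2.07 times the count, so these two scattered readings put the count at concentration to the power 0.664.

Now take the share. If J takes L about as fast as X does, a selectivity factor near one, the share of J is the count divided by its exponential less one. For cedar this gives 83.6%, and the row reads 82.3%.

My own reckoning scales ash to 10 mM and multiplies by 4 portions, as if each gave what the first gave in ash, which gives north-east a turnover count of 0.879 and a share of 62.4%. Assuming the count follows the L in a portion by the same power, north has 2.21 and a share of 27.2%. Ash and cedar were not dosed on the 12 s schedule, so I leave south and east uncounted.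

The forecast differs from my shares. It gives north-east > south > north > east, with 56% at the top and 1.1% at the bottom, on the ground that “The J share therefore depends only on the exposure ∫L dt.”

The flasks give north-east > south > east > north, with north-east at 51.5% and north at 16.4%. At 2.50 min, north-east holds 18.4% of X and 5.67% of G, a mono adduct at the other site, for which the readings have no column. Its J and Z give a count of 1.42, higher than my 0.879, by a factor of 1.62.

    X + L → G (k = 0.579 M⁻¹ s⁻¹)
    L + J → Z (k = 0.855 M⁻¹ s⁻¹)
    2 L → Q (k = 0.849 M⁻¹ s⁻¹)
    X + L → J (k = 1.54 M⁻¹ s⁻¹)
    L + G → Z (k = 3.22 M⁻¹ s⁻¹)

Take the neighbour of north-east with 6.0 mM of X, its equivalents and time held. My estimate, scaled by the same power and the same factor, gives a count of 1.01 and a share of 57.9%. The computed flask has a count of 1.08 and a share of J of 59.0%.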